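The cyclopentane is cut between the isopropyl carbinol carbon C4 and the ring-fusion methine C5. This exploits the aldol array O–C4–C5–C6–O, which ties the tertiary alcohol of the five-membered ring to the acyloxy carbon C6 of the seven-membered ring. The precursor is an acyclic keto acid, cut out of a Diels–Alder cyclohexene that sets quaternary C1. An isothiourea-catalysed aldol-lactonisation forms C4–C5, fixes both stereocentres and traps the fragile tertiary aldolate as a temporary cis-fused β-lactone. Its carbonyl becomes C6. The two trans arms are finally joined by an aldol condensation that gives the cycloheptene carbaldehyde.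

Key step: step 6

Atom labels (daucane numbering, used throughout):
- C1: quaternary ring-fusion carbon bearing CH3
- C2, C3: cyclopentane CH2
- C4: carbinol carbon bearing isopropyl
- C5: ring-fusion CH
- C6: acyloxy-bearing CH
- C7: CH2
- C8: formyl-bearing alkene carbon
- C9: alkene CH
- C10: CH2
- C14: formyl carbon

Assumption: the antipodes of the two chiral catalysts (steps 2 and 6) are written as the usual face-shielding models predict. Both antipodes of each are available, so the mirror-image catalyst is taken if the sense of induction proves opposite.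

Step 1
Reactants: 1 3-methylbut-1-yne; 2 ethylene
Product: 3 2-isopropylbuta-1,3-diene
Conditions: ethylene (4 atm), second-generation Grubbs catalyst RuCl2(=CHPh)(PCy3)(H2IMes) (2 mol%), CH2Cl2, rt; the volatile diene is used as a solution
Reagents that add atoms: none
Why: Cross enyne metathesis of a terminal alkyne with ethylene is a known direct route to 2-substituted buta-1,3-dienes and creates no stereocentre.

Step 2
Reactants: 3 2-isopropylbuta-1,3-diene; 4 methacrolein
Product: 5 (S)-4-isopropyl-1-methylcyclohex-3-ene-1-carbaldehyde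
Conditions: oxazaborolidinium triflimide from (S)-α,α-diphenylprolinol, o-tolylboroxine and Tf2NH (10 mol%), CH2Cl2, −78 °C
Reagents that add atoms: none
Why: In this catalytic enantioselective Diels–Alder reaction the protonated oxazaborolidine binds the formyl group of the 2-substituted acrolein and shields one alkene face, so the para-selective cycloaddition (largest diene coefficient at the CH2 next to the isopropyl-bearing carbon) sets quaternary C1.

Step 3
Reactants: 5 (S)-4-isopropyl-1-methylcyclohex-3-ene-1-carbaldehyde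
Product: 6 (S)-1-isopropyl-4-(2-methoxyethenyl)-4-methylcyclohex-1-ene (E/Z mixture at the enol ether)
Conditions: MeOCH2PPh3Cl, KOtBu, THF, 0 °C → rt
Reagents that add atoms: (methoxymethyl)triphenylphosphonium chloride, COC[P+](c1ccccc1)(c1ccccc1)c1ccccc1.[Cl-]
Why: The Wittig homologation with the non-stabilised methoxymethylene ylide works on hindered, non-enolisable aldehydes, adds C9 and leaves C1 untouched, and the enol ether geometry is irrelevant.

Step 4
Reactants: 6 (S)-1-isopropyl-4-(2-methoxyethenyl)-4-methylcyclohex-1-ene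
Product: 7 (S)-4-(2,2-dimethoxyethyl)-1-isopropyl-4-methylcyclohex-1-ene
Conditions: MeOH, PPTS (cat.), rt
Reagents that add atoms: methanol, CO
Why: Acid-catalysed addition of methanol to the enol ether (acetalisation) masks the future C9 aldehyde in a form that survives ozone, base, hydride and Grignard reagents, while the trisubstituted ring alkene is inert to the mild acid.

Step 5
Reactants: 7 (S)-4-(2,2-dimethoxyethyl)-1-isopropyl-4-methylcyclohex-1-ene
Product: 9 (R)-3-(2,2-dimethoxyethyl)-3,7-dimethyl-6-oxooctanoic acid, via keto aldehyde 8 (not isolated)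
Conditions: O3, CH2Cl2, −78 °C; Me2S, → rt; concentrate; then NaClO2, NaH2PO4, 2-methylbut-2-ene, tBuOH/H2O, rt
Reagents that add atoms: ozone, [O-][O+]=O; sodium chlorite, [Na+].[O-]Cl=O
Why: Ozonolysis cleaves the only C=C bond, the temporary C4=C6 bond of the Diels–Alder ring, to the isopropyl ketone and the aldehyde, and the Pinnick oxidation takes the aldehyde to the acid without touching ketone, acetal or C1.

Step 6
Reactants: 9 (R)-3-(2,2-dimethoxyethyl)-3,7-dimethyl-6-oxooctanoic acid
Product: 12 (1R,2R,5R)-2-(2,2-dimethoxyethyl)-5-isopropyl-2-methyl-6-oxabicyclo[3.2.0]heptan-7-one, via mixed tosyl anhydride 10 (not isolated), via ammonium enolate 11 (not isolated)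
Conditions: TsCl (1.5 equiv), (R)-HBTM (homobenzotetramisole, 20 mol%), LiCl (1 equiv), iPr2NEt (4 equiv), CH2Cl2, rt, slow addition of 9 by syringe pump
Reagents that add atoms: none
Why: TsCl turns 9 into mixed anhydride 10, the isothiourea is acylated and deprotonated to the (Z)-ammonium enolate 11, C5 adds to the LiCl-activated C4 ketone, and the aldolate oxygen attacks the acylammonium carbon to release the catalyst and β-lactone 12. The closest known reaction type is the nucleophile-catalysed aldol-lactonisation of keto acids to cyclopentane-fused β-lactones. The cyclopentane closes in a 5-(enolexo)-exo-trig aldol step and the oxetanone in a 4-exo-trig acyl substitution. C5 is controlled by the catalyst, whose pseudoaxial phenyl group blocks one face of the planar, S···O-locked enolate, and the substrate reinforces this because C6 ends up cis to the small C1 methyl and trans to the larger dimethoxyethyl arm, which is the trans relation of C6 and C10 that the trans ring fusion needs. C4 is controlled by the lactonisation itself, since only the aldolate with its oxygen cis to C6 can close the four-membered ring while the other one reverts by retro-aldol, so oxygen is cis and isopropyl trans to C6. The step needs enolisation at C5 rather than next to the ketone, which the far higher acidity of the acylammonium salt secures, and it needs the aldol to outrun self-condensation of the activated acid, which slow addition and the gem-disubstituted C1 favour.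

Step 7
Reactants: 12 (1R,2R,5R)-2-(2,2-dimethoxyethyl)-5-isopropyl-2-methyl-6-oxabicyclo[3.2.0]heptan-7-one
Product: 13 (1R,2R,5R)-5-(2,2-dimethoxyethyl)-2-hydroxy-2-isopropyl-5-methylcyclopentane-1-carbaldehyde
Conditions: iBu2AlH (1.1 equiv), CH2Cl2, −78 °C; aq. potassium sodium tartrate
Reagents that add atoms: none
Why: Partial hydride reduction of the strained lactone carbonyl at low temperature should stop at the aldehyde level and free the C4 hydroxyl, with C4 and C5 unchanged because the formyl group already sits in its more stable position trans to isopropyl.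

Step 8
Reactants: 13 (1R,2R,5R)-5-(2,2-dimethoxyethyl)-2-hydroxy-2-isopropyl-5-methylcyclopentane-1-carbaldehyde; 14 2-(2-bromoethyl)-1,3-dioxolane
Product: 15 (1R,2S,3R)-3-(2,2-dimethoxyethyl)-2-[(1S)-3-(1,3-dioxolan-2-yl)-1-hydroxypropyl]-1-isopropyl-3-methylcyclopentan-1-ol
Conditions: 14, Mg, THF, ≤ 25 °C; then 13 (0.33 equiv relative to the reagent), THF, −78 → −40 °C; aq. NH4Cl
Reagents that add atoms: none
Why: In this chelation-controlled Grignard addition the magnesium alkoxide of the C4 hydroxyl binds the aldehyde oxygen and the nucleophile enters the carbonyl face flanked by H5, away from quaternary C1, which gives the (S)-carbinol at C6, anti to the C4 oxygen.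

Step 9
Reactants: 15 (1R,2S,3R)-3-(2,2-dimethoxyethyl)-2-[(1S)-3-(1,3-dioxolan-2-yl)-1-hydroxypropyl]-1-isopropyl-3-methylcyclopentan-1-ol; 16 4-(methoxymethoxy)benzoic acid
Product: 17 (1S)-1-[(1S,2R,5R)-5-(2,2-dimethoxyethyl)-2-hydroxy-2-isopropyl-5-methylcyclopentyl]-3-(1,3-dioxolan-2-yl)propyl 4-(methoxymethoxy)benzoate
Conditions: EDC·HCl, DMAP, CH2Cl2, rt
Reagents that add atoms: none
Why: The Steglich esterification acylates only the secondary C6 hydroxyl, because the tertiary C4 hydroxyl next to isopropyl is too hindered, and it proceeds with retention at C6.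

Step 10
Reactants: 17 (1S)-1-[(1S,2R,5R)-5-(2,2-dimethoxyethyl)-2-hydroxy-2-isopropyl-5-methylcyclopentyl]-3-(1,3-dioxolan-2-yl)propyl 4-(methoxymethoxy)benzoate
Product: 18 (1S)-1-[(1S,2R,5R)-2-hydroxy-2-isopropyl-5-methyl-5-(2-oxoethyl)cyclopentyl]-4-oxobutyl 4-hydroxybenzoate
Conditions: 2 M aq. HCl, THF, rt → 40 °C
Reagents that add atoms: water, O
Why: Aqueous acid hydrolysis cleaves the dimethyl acetal, the dioxolane and the aryl methoxymethyl ether in one operation, under conditions that the benzoate ester and the tertiary alcohol should survive.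

Step 11
Reactants: 18 (1S)-1-[(1S,2R,5R)-2-hydroxy-2-isopropyl-5-methyl-5-(2-oxoethyl)cyclopentyl]-4-oxobutyl 4-hydroxybenzoate
Product: 20 (3R,3aS,4S,8aR)-6-formyl-3-hydroxy-3-isopropyl-8a-methyl-1,2,3,3a,4,5,8,8a-octahydroazulen-4-yl 4-hydroxybenzoate (target), via aldol adduct 19 (not isolated)
Conditions: dibenzylammonium trifluoroacetate (0.5 equiv), toluene (high dilution), 60 °C
Reagents that add atoms: none
Why: In this amine-salt-catalysed intramolecular aldol condensation the enamine of the unhindered C14 aldehyde attacks the C9 aldehyde through C8 in a 7-(enolexo)-exo-trig closure and loss of water gives the conjugated enal, whereas the alternative enamine carbon C10 is neopentyl and much slower, and no stereocentre is formed or touched.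

Compound list
1 | 3-methylbut-1-yne | CC(C)C#C | starting material
2 | ethylene | C=C | starting material
3 | 2-isopropylbuta-1,3-diene | C=CC(=C)C(C)C | intermediate
4 | methacrolein | CC(=C)C=O | starting material
5 | (S)-4-isopropyl-1-methylcyclohex-3-ene-1-carbaldehyde | O=C[C@]1(C)CC=C(C(C)C)CC1 | intermediate
6 | (S)-1-isopropyl-4-(2-methoxyethenyl)-4-methylcyclohex-1-ene (E/Z mixture) | COC=C[C@]1(C)CC=C(C(C)C)CC1 | intermediate
7 | (S)-4-(2,2-dimethoxyethyl)-1-isopropyl-4-methylcyclohex-1-ene | COC(OC)C[C@]1(C)CC=C(C(C)C)CC1 | intermediate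
8 | (S)-3-(2,2-dimethoxyethyl)-3,7-dimethyl-6-oxooctanal (keto aldehyde, not isolated) | O=CC[C@@](C)(CC(OC)OC)CCC(=O)C(C)C | intermediate
9 | (R)-3-(2,2-dimethoxyethyl)-3,7-dimethyl-6-oxooctanoic acid | OC(=O)C[C@@](C)(CC(OC)OC)CCC(=O)C(C)C | intermediate
10 | mixed anhydride of 9 and p-toluenesulfonic acid (not isolated) | Cc1ccc(cc1)S(=O)(=O)OC(=O)C[C@@](C)(CC(OC)OC)CCC(=O)C(C)C | intermediate
11 | zwitterionic C5 ammonium enolate of the N-acyl (R)-HBTM salt of 9 (not isolated) | C1CN2c3ccccc3SC2=[N+]([C@H]1c1ccccc1)C([O-])=C[C@@](C)(CC(OC)OC)CCC(=O)C(C)C | intermediate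
12 | (1R,2R,5R)-2-(2,2-dimethoxyethyl)-5-isopropyl-2-methyl-6-oxabicyclo[3.2.0]heptan-7-one | O=C1O[C@@]2(C(C)C)CC[C@](C)(CC(OC)OC)[C@@H]12 | intermediate
13 | (1R,2R,5R)-5-(2,2-dimethoxyethyl)-2-hydroxy-2-isopropyl-5-methylcyclopentane-1-carbaldehyde | O=C[C@H]1[C@](O)(C(C)C)CC[C@]1(C)CC(OC)OC | intermediate
14 | 2-(2-bromoethyl)-1,3-dioxolane | BrCCC1OCCO1 | starting material
15 | (1R,2S,3R)-3-(2,2-dimethoxyethyl)-2-[(1S)-3-(1,3-dioxolan-2-yl)-1-hydroxypropyl]-1-isopropyl-3-methylcyclopentan-1-ol | O[C@@H](CCC1OCCO1)[C@H]2[C@](O)(C(C)C)CC[C@]2(C)CC(OC)OC | intermediate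
16 | 4-(methoxymethoxy)benzoic acid | COCOc1ccc(cc1)C(=O)O | starting material
17 | C6 4-(methoxymethoxy)benzoate of 15 | COCOc1ccc(cc1)C(=O)O[C@@H](CCC2OCCO2)[C@H]3[C@](O)(C(C)C)CC[C@]3(C)CC(OC)OC | intermediate
18 | (1S)-1-[(1S,2R,5R)-2-hydroxy-2-isopropyl-5-methyl-5-(2-oxoethyl)cyclopentyl]-4-oxobutyl 4-hydroxybenzoate | Oc1ccc(cc1)C(=O)O[C@@H](CCC=O)[C@H]2[C@](O)(C(C)C)CC[C@]2(C)CC=O | intermediate
19 | bicyclic aldol adduct, 9-hydroxy-8,9-dihydro form of the target (mixture at C8 and C9, not isolated) | CC(C)[C@]1(O)CC[C@]2(C)CC(O)C(C=O)C[C@H](OC(=O)c3ccc(O)cc3)[C@H]21 | intermediate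
20 | (3R,3aS,4S,8aR)-6-formyl-3-hydroxy-3-isopropyl-8a-methyl-1,2,3,3a,4,5,8,8a-octahydroazulen-4-yl 4-hydroxybenzoate | CC(C)[C@]1(O)CC[C@]2(C)CC=C(C=O)C[C@H](OC(=O)c3ccc(O)cc3)[C@H]21 | target

Total step count: 11. Longest linear sequence: 11 steps (from 1).

Steps most likely to fail

Step 6. The neopentyl ammonium enolate may add too slowly to the hindered isopropyl ketone. Self-condensation of the activated acid would then take over, or catalyst control could erode.
- The fallback is a stoichiometric, auxiliary-controlled titanium aldol that sets out from 9 and comes back at 13.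
- The acid is coupled (PivCl, Et3N, then LiCl and the 4-benzyl-oxazolidin-2-one enantiomer that delivers (1R,2R,5R)-13) to the N-acyl oxazolidinone F1.
- Soft enolisation with TiCl4 and iPr2NEt in CH2Cl2 at −78 °C touches only the chelated imide. The chlorotitanium enolate adds to the tethered ketone and gives the β-hydroxy imide F2, held as a stable titanium chelate.
- LiBH4 in Et2O with one equivalent of water removes the auxiliary and gives the diol F3.
- TEMPO with PhI(OAc)2 oxidises only the primary alcohol of F3 to aldehyde 13.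

Step 11. The closure may go through the wrong enamine carbon (C10), or oligomerisation may win over formation of the seven-membered ring.
- The fallback replaces the aldol closure by ring-closing metathesis. It sets out from 13 and comes back at 20.
- A Barbier allylation of 13 with 2-(bromomethyl)prop-2-en-1-yl tert-butyldimethylsilyl ether and In powder in THF/H2O gives the homoallylic diol F4.
- EDC/DMAP esterification with 16 gives the benzoate F5.
- PPTS in wet acetone hydrolyses only the dimethyl acetal and gives the aldehyde F6.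
- Ph3P=CH2 converts F6 into the allyl compound F7.
- The second-generation Grubbs catalyst RuCl2(=CHPh)(PCy3)(H2IMes) in refluxing CH2Cl2 closes the trisubstituted cycloheptene F8.
- HCl in MeOH/THF removes the silyl and methoxymethyl groups and gives the allylic alcohol F9.
- MnO2 oxidises the allylic alcohol to 20.

Step 8. Facial selectivity may be poor if the magnesium chelate is not maintained, and the β-alkoxide aldehyde may open by retro-aldol reaction.

Further compounds
F1 | step 6 | 4-benzyl-3-[(R)-3-(2,2-dimethoxyethyl)-3,7-dimethyl-6-oxooctanoyl]oxazolidin-2-one (auxiliary stereocentre left unspecified in the SMILES of F1 and F2) | O=C1OCC(Cc2ccccc2)N1C(=O)C[C@@](C)(CC(OC)OC)CCC(=O)C(C)C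
F2 | step 6 | 4-benzyl-3-{[(1R,2R,5R)-5-(2,2-dimethoxyethyl)-2-hydroxy-2-isopropyl-5-methylcyclopentyl]carbonyl}oxazolidin-2-one | O=C1OCC(Cc2ccccc2)N1C(=O)[C@H]1[C@](O)(C(C)C)CC[C@]1(C)CC(OC)OC
F3 | step 6 | (1R,2S,3R)-3-(2,2-dimethoxyethyl)-2-(hydroxymethyl)-1-isopropyl-3-methylcyclopentan-1-ol | OC[C@H]1[C@](O)(C(C)C)CC[C@]1(C)CC(OC)OC
F4 | step 11 | (1R,2S,3R)-2-[(1S)-3-{[(tert-butyldimethylsilyl)oxy]methyl}-1-hydroxybut-3-en-1-yl]-3-(2,2-dimethoxyethyl)-1-isopropyl-3-methylcyclopentan-1-ol | O[C@@H](CC(=C)CO[Si](C)(C)C(C)(C)C)[C@H]1[C@](O)(C(C)C)CC[C@]1(C)CC(OC)OC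
F5 | step 11 | C6 4-(methoxymethoxy)benzoate of F4 | COCOc1ccc(cc1)C(=O)O[C@@H](CC(=C)CO[Si](C)(C)C(C)(C)C)[C@H]2[C@](O)(C(C)C)CC[C@]2(C)CC(OC)OC
F6 | step 11 | C9 aldehyde from F5 (2-oxoethyl arm at C1) | COCOc1ccc(cc1)C(=O)O[C@@H](CC(=C)CO[Si](C)(C)C(C)(C)C)[C@H]2[C@](O)(C(C)C)CC[C@]2(C)CC=O
F7 | step 11 | diene from F6 (allyl arm at C1) | COCOc1ccc(cc1)C(=O)O[C@@H](CC(=C)CO[Si](C)(C)C(C)(C)C)[C@H]2[C@](O)(C(C)C)CC[C@]2(C)CC=C
F8 | step 11 | (3R,3aS,4S,8aR)-6-{[(tert-butyldimethylsilyl)oxy]methyl}-3-hydroxy-3-isopropyl-8a-methyl-1,2,3,3a,4,5,8,8a-octahydroazulen-4-yl 4-(methoxymethoxy)benzoate | CC(C)[C@]1(O)CC[C@]2(C)CC=C(CO[Si](C)(C)C(C)(C)C)C[C@H](OC(=O)c3ccc(OCOC)cc3)[C@H]21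
F9 | step 11 | (3R,3aS,4S,8aR)-3-hydroxy-6-(hydroxymethyl)-3-isopropyl-8a-methyl-1,2,3,3a,4,5,8,8a-octahydroazulen-4-yl 4-hydroxybenzoate | CC(C)[C@]1(O)CC[C@]2(C)CC=C(CO)C[C@H](OC(=O)c3ccc(O)cc3)[C@H]21
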